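The runs were computed from invented constants, noise included.

The noon run reads 101% as open intermediate and product together at 1.00 min, more than the partner charged, which is 76.0% of the starting material, so I take it that opening uses no partner.

| setting | noon | flask |
|---|---|---|
| starting material | 0.50 M | 0.50 M |
| partner | 0.38 M | 0.750 M |
| remark | run made earlier |  |
| time |  | 40 min |

noon run (percent of the starting material charged)

| time / min | open intermediate / % | product / % |
|---|---|---|
| 1.00 | 84 | 17 |
| 3.00 | 72 | 28 |
| 5.00 | 68 | 31 |
| 8.00 | 67 | 33 |

(scatter of a reading: 1.5 percentage points)

1. when, up to 40 min, the flask holds most open intermediate
2. the amount of open intermediate, in percent of the starting material charged, at that time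
3. earliest time at which at least nineteen twentieths of that best amount are there, in min
4. latest time at which they still are, in min



Where does product stop? At noon it reads 31% at 5.00 min and 33% at 8.00 min, a step near the scatter, so I treat the last reading as a plateau. If each product holds one partner, 0.215 M of partner stands unbound. This gives 2.29 /M, the plateau quotient, [product] over [open intermediate] times [unbound partner]. It is forward rate over back rate, so time drops out: an equilibrium constant, read here with the scatter of the readings.

What does it give for the flask? Solving the same quotient with the flask's charges gives 0.264 M of product, which leaves 47.3% open intermediate at the end.

How high is the peak above that? The noon readings begin at 1.00 min, with their highest value already first, so they show no peak, and my reckoning stops at the end level. The forecast puts the peak at 0.3 min with 86%, the window from 0.2 min to 0.6 min, and says the amount “then falls toward about 47% at equilibrium”.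

The flask peaks at 0.486 min with 76.5%, and the window runs from 0.308 min to 0.794 min.

    starting material → open intermediate (k = 0.0970 /s)
    open intermediate + second intermediate ⇌ product (K = 2.20 /M, k = 0.560 /M/s)
    partner → second intermediate (k = 0.0110 /s)

In the flask at 40.0 min the binding of open intermediate to second intermediate relaxes, both ways together, with a half-life of 1.04 s, shorter than the 1.1 min half-life of partner turning into second intermediate by that step alone. In the flask at 0.486 min, with second intermediate taking the place of unbound partner, the quotient times the 0.118 M of second intermediate gives 0.270, while product over open intermediate stands at 0.230. For the neighbour charged with 1.9 M of partner, the quotient gives 22.4% open intermediate, and that flask ends with 23.1%.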